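Ring B is opened across its 1,3-diene: at the C8 carbinol level, the C6=C7 ring alkene carrying the C11=C12 isopropenyl group on C7 is the signature of an enyne metathesis between a vinyl group on the quaternary C5 of ring A and a C7≡C11 methyl alkyne. One ruthenium-catalysed step forms C6–C7, closes ring B and transfers a methylene to C11. The precursor is a fully stereodefined ring A cyclohexane (C3 senecioate, C4 and C5 methyls, C5 vinyl) whose C10 side chain already bears the C9 tiglate, a C8 tetrahydropyranyl ether and the propynyl unit; afterwards only C8 unmasking, oxidation and a 1,4-reduction remain.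

Key step: step 13

Remark: locants C1–C15 follow the eremophilane skeleton of the target (ring A: C1–C5 and C10; ring B: C5–C10); three centres that are erased later are carried without control: the methyl-bearing ring carbon of 4–6 (left undefined, planarised in step 5), the acetal carbon of the tetrahydropyranyl group (left undefined, removed in step 14) and C8 (drawn as the expected 8R isomer, oxidised in step 15).

Step 1
Reactants: 1 (3E)-3-methylpent-3-en-2-one
Product: 2 triisopropyl{[(3E)-3-methylpenta-1,3-dien-2-yl]oxy}silane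
Conditions: TIPSOTf, Et3N, CH2Cl2, 0 °C
Reagents that add atoms: triisopropylsilyl trifluoromethanesulfonate, CC(C)[Si](OS(=O)(=O)C(F)(F)F)(C(C)C)C(C)C
Why: Silyl enol ether formation by soft enolisation: the O-silylated enone loses a proton from the α′-methyl group, which should give the cross-conjugated 2-silyloxy-1,3-diene with the (E)-alkene untouched.

Step 2
Reactants: 2 triisopropyl{[(3E)-3-methylpenta-1,3-dien-2-yl]oxy}silane; 3 2,2,2-trifluoroethyl prop-2-enoate
Product: 4 2,2,2-trifluoroethyl (1R)-2,3-dimethyl-4-[(triisopropylsilyl)oxy]cyclohex-3-ene-1-carboxylate (both C2 epimers)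
Conditions: (S)-3,3-diphenyl-1-(2-methylphenyl)tetrahydro-1H,3H-pyrrolo[1,2-c][1,3,2]oxazaborole·HN(SO2CF3)2 (15 mol%), CH2Cl2, −78 → −20 °C
Reagents that add atoms: none
Why: Catalytic enantioselective Diels–Alder reaction: the silyloxy group (para) and the terminal methyl (ortho) both direct the ester-bearing carbon to the methyl-bearing diene terminus, and the chiral oxazaborolidinium cation shields one face of the coordinated acrylate so that the diene should add to the Si face of its α-carbon, which sets C10 (ring C1) as R; the endo/exo ratio at the neighbouring carbon is irrelevant because that centre is planarised in step 5.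

Step 3
Reactants: 4 2,2,2-trifluoroethyl (1R)-2,3-dimethyl-4-[(triisopropylsilyl)oxy]cyclohex-3-ene-1-carboxylate
Product: 5 {(1R)-2,3-dimethyl-4-[(triisopropylsilyl)oxy]cyclohex-3-en-1-yl}methanol (both C2 epimers)
Conditions: LiAlH4, Et2O, 0 °C
Reagents that add atoms: none
Why: Hydride reduction of the activated ester to the primary alcohol; the silyl enol ether is inert to LiAlH4, and removing the carbonyl now means that C10 is never γ to an enone and α to an ester at the same time, so it cannot racemise later.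

Step 4
Reactants: 5 {(1R)-2,3-dimethyl-4-[(triisopropylsilyl)oxy]cyclohex-3-en-1-yl}methanol
Product: 6 ({(4R)-4-[(benzyloxy)methyl]-2,3-dimethylcyclohex-1-en-1-yl}oxy)triisopropylsilane (both C3 epimers)
Conditions: NaH, BnBr, Bu4NI (cat.), THF, 0 °C → rt
Reagents that add atoms: benzyl bromide, BrCc1ccccc1
Why: Williamson etherification of the alkoxide; the benzyl ether tolerates divalent palladium and the cuprate and is cleaved without an extra operation in step 7.

Step 5
Reactants: 6 ({(4R)-4-[(benzyloxy)methyl]-2,3-dimethylcyclohex-1-en-1-yl}oxy)triisopropylsilane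
Product: 7 (4R)-4-[(benzyloxy)methyl]-2,3-dimethylcyclohex-2-en-1-one
Conditions: Pd(OAc)2 (1.1 equiv), MeCN, rt → 40 °C
Reagents that add atoms: none
Why: Saegusa–Ito oxidation: the regiodefined silyl enol ether is converted into the divalent palladium enolate at C4, and β-hydride elimination of the C5 hydrogen should give the tetrasubstituted enone, erasing the uncontrolled centre while C10 stays untouched.

Step 6
Reactants: 7 (4R)-4-[(benzyloxy)methyl]-2,3-dimethylcyclohex-2-en-1-one; 8 vinylmagnesium bromide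
Product: 10 (2R,3S,4R)-4-[(benzyloxy)methyl]-3-ethenyl-2,3-dimethylcyclohexan-1-one, via trimethylsilyl enol ether 9 (not isolated)
Conditions: CuBr·SMe2 (20 mol%), Me3SiCl, THF, −78 → −30 °C; then 1 M HCl, THF, 0 °C
Reagents that add atoms: chlorotrimethylsilane, C[Si](C)(C)Cl (its silyl group sits only in 9)
Why: Copper-catalysed 1,4-addition of a vinyl Grignard reagent accelerated by Me3SiCl: the nucleophile should attack C5 of the half-chair axially and trans to the C10 substituent, which creates the quaternary centre (vinyl α, methyl β), and hydrolysis of 9 protonates C4 axially from the face opposite the axial C5 methyl, which leaves the C4 methyl equatorial and cis to the C5 methyl (this is also the more stable epimer, so NaOMe/MeOH can correct the ratio).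

Step 7
Reactants: 10 (2R,3S,4R)-4-[(benzyloxy)methyl]-3-ethenyl-2,3-dimethylcyclohexan-1-one
Product: 11 (1R,2R,3S,4R)-3-ethenyl-4-(hydroxymethyl)-2,3-dimethylcyclohexan-1-ol
Conditions: Li, NH3(l)/THF, t-BuOH, −78 °C; then NH4Cl
Reagents that add atoms: none
Why: Dissolving-metal reduction: protonation of the ketyl under thermodynamic control should give the equatorial 3α-alcohol (hydride reagents would approach away from the axial C5 methyl and give the axial alcohol), the same conditions cleave the benzyl ether, and the isolated vinyl group is not reduced at −78 °C.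

Step 8
Reactants: 11 (1R,2R,3S,4R)-3-ethenyl-4-(hydroxymethyl)-2,3-dimethylcyclohexan-1-ol
Product: 12 (1R,2R,3R,4R)-2-ethenyl-4-hydroxy-2,3-dimethylcyclohexane-1-carbaldehyde
Conditions: TEMPO (10 mol%), PhI(OAc)2, CH2Cl2, rt
Reagents that add atoms: none
Why: Oxoammonium (TEMPO) oxidation with PhI(OAc)2 as terminal oxidant, selective for the primary over the hindered secondary alcohol; the trans-1,4 arrangement excludes lactol formation and the near-neutral medium leaves C10 untouched.

Step 9
Reactants: 12 (1R,2R,3R,4R)-2-ethenyl-4-hydroxy-2,3-dimethylcyclohexane-1-carbaldehyde; 13 3-methylbut-2-enoyl chloride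
Product: 14 (1R,2R,3R,4R)-3-ethenyl-4-formyl-2,3-dimethylcyclohexyl 3-methylbut-2-enoate
Conditions: pyridine, DMAP (cat.), CH2Cl2, 0 °C
Reagents that add atoms: none
Why: DMAP-catalysed O-acylation of the equatorial secondary alcohol under weakly basic conditions that should neither deconjugate the acyl group nor enolise the hindered aldehyde; with the senecioate in place now, no acylation is needed once the isomerisation-prone β,γ-unsaturated ketone exists.

Step 10
Reactants: 15 but-2-yn-1-ol
Product: 16 2-(but-2-yn-1-yloxy)oxane (racemic)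
Conditions: 3,4-dihydro-2H-pyran, PPTS (cat.), CH2Cl2, rt
Reagents that add atoms: 3,4-dihydro-2H-pyran, C1=COCCC1
Why: Acid-catalysed addition of the alcohol to the enol ether (tetrahydropyranyl acetal formation); the acetal withstands n-BuLi and is removed later under very mild acid.

Step 11
Reactants: 14 (1R,2R,3R,4R)-3-ethenyl-4-formyl-2,3-dimethylcyclohexyl 3-methylbut-2-enoate; 16 2-(but-2-yn-1-yloxy)oxane
Product: 19 (1R,2R,3R,4R)-3-ethenyl-4-[(1S,2R)-1-hydroxy-2-(oxan-2-yloxy)pent-3-yn-1-yl]-2,3-dimethylcyclohexyl 3-methylbut-2-enoate, via lithiated propargyl ether 17 (not isolated), via alkoxyallenylzinc bromide 18 (not isolated)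
Conditions: 16, n-BuLi, THF, −78 °C; ZnBr2, −78 → −40 °C; then 14, −78 → −20 °C; aq NH4Cl
Reagents that add atoms: n-butyllithium, [Li]CCCC (lithium only in 17); zinc dibromide, Br[Zn]Br (zinc and bromine only in 18)
Why: Addition of a γ-alkoxyallenylzinc to an aldehyde (SE2′ through a cyclic transition state): α-lithiation of the propargylic ether and transmetalation give 18, which bonds through its oxygen-bearing carbon to give the homopropargylic alcohol; C9 is set by Felkin–Anh control from C10 (attack anti to the quaternary C5, with C1 flanking the carbonyl oxygen), which corresponds to 9S, the cyclic transition state gives the anti C8/C9 relationship (8R, of no consequence), and the senecioate is inert to the organozinc.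

Step 12
Reactants: 19 (1R,2R,3R,4R)-3-ethenyl-4-[(1S,2R)-1-hydroxy-2-(oxan-2-yloxy)pent-3-yn-1-yl]-2,3-dimethylcyclohexyl 3-methylbut-2-enoate; 20 (2E)-2-methylbut-2-enoyl chloride
Product: 21 (1S,2R)-1-{(1R,2R,3R,4R)-2-ethenyl-2,3-dimethyl-4-[(3-methylbut-2-enoyl)oxy]cyclohexyl}-2-(oxan-2-yloxy)pent-3-yn-1-yl (2E)-2-methylbut-2-enoate
Conditions: pyridine, DMAP (cat.), CH2Cl2, 0 → 40 °C
Reagents that add atoms: none
Why: Acylation of the hindered C9 alcohol with the acid chloride under nucleophilic catalysis; the (E)-2-methylbut-2-enoyl group is the thermodynamically stable isomer, and the acetal and the senecioate are untouched under basic conditions.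

Step 13
Reactants: 21 (1S,2R)-1-{(1R,2R,3R,4R)-2-ethenyl-2,3-dimethyl-4-[(3-methylbut-2-enoyl)oxy]cyclohexyl}-2-(oxan-2-yloxy)pent-3-yn-1-yl (2E)-2-methylbut-2-enoate
Product: 22 (1S,2R,4aR,5R,6R,8aR)-4a,5-dimethyl-6-[(3-methylbut-2-enoyl)oxy]-2-(oxan-2-yloxy)-3-(prop-1-en-2-yl)-1,2,4a,5,6,7,8,8a-octahydronaphthalen-1-yl (2E)-2-methylbut-2-enoate
Conditions: (H2IMes)(PCy3)Cl2Ru=CHPh (second-generation Grubbs catalyst, 10 mol%), ethene (1 atm), toluene, 80 °C
Reagents that add atoms: none
Why: Enyne metathesis in the yne-then-ene order: the ruthenium methylidene formed under ethene adds across C7≡C11 (CH2 to C11, ruthenium to C7) through a ruthenacyclobutene, and the resulting vinylcarbene at C7 captures the C5 vinyl group through a ruthenacyclobutane that collapses to C6=C7 and returns the methylidene. The closest known reaction type is the ring-closing metathesis of 1,7-enynes to 1-alkenylcyclohexenes with this catalyst under ethene. Ring B closes in the exo mode to the six-membered ring, and no stereocentre is created. The step needs six- over seven-membered closure and reaction at the alkyne in preference to the two enoates: the 1,7-tether, the trans-diequatorial C5–C6 and C10–C9 arms on the ring A chair and the ethene atmosphere (which returns a mis-oriented carbene or an acyclic 1,3-diene to productive intermediates) secure the first, and the inertness of the trisubstituted, electron-poor tiglate and senecioate alkenes toward this carbene secures the second. The propargylic acetal and both esters are spectators.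

Step 14
Reactants: 22 (1S,2R,4aR,5R,6R,8aR)-4a,5-dimethyl-6-[(3-methylbut-2-enoyl)oxy]-2-(oxan-2-yloxy)-3-(prop-1-en-2-yl)-1,2,4a,5,6,7,8,8a-octahydronaphthalen-1-yl (2E)-2-methylbut-2-enoate
Product: 23 (1S,2R,4aR,5R,6R,8aR)-2-hydroxy-4a,5-dimethyl-6-[(3-methylbut-2-enoyl)oxy]-3-(prop-1-en-2-yl)-1,2,4a,5,6,7,8,8a-octahydronaphthalen-1-yl (2E)-2-methylbut-2-enoate
Conditions: PPTS, MeOH, 40 °C
Reagents that add atoms: none
Why: Acid-catalysed transacetalisation to methanol removes the tetrahydropyranyl group; pyridinium tosylate is too weak to ionise the allylic C8–O bond or to promote acyl migration from O9 to O8.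

Step 15
Reactants: 23 (1S,2R,4aR,5R,6R,8aR)-2-hydroxy-4a,5-dimethyl-6-[(3-methylbut-2-enoyl)oxy]-3-(prop-1-en-2-yl)-1,2,4a,5,6,7,8,8a-octahydronaphthalen-1-yl (2E)-2-methylbut-2-enoate
Product: 24 (1S,4aR,5R,6R,8aR)-4a,5-dimethyl-6-[(3-methylbut-2-enoyl)oxy]-2-oxo-3-(prop-1-en-2-yl)-1,2,4a,5,6,7,8,8a-octahydronaphthalen-1-yl (2E)-2-methylbut-2-enoate
Conditions: Dess–Martin periodinane, pyridine, CH2Cl2, 0 °C → rt
Reagents that add atoms: none
Why: Dess–Martin oxidation of the allylic secondary alcohol under buffered, non-basic conditions should give the cross-conjugated dienone without touching C9, whose equatorial acyloxy group is also the stable arrangement; both C8 epimers converge here.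

Step 16
Reactants: 24 (1S,4aR,5R,6R,8aR)-4a,5-dimethyl-6-[(3-methylbut-2-enoyl)oxy]-2-oxo-3-(prop-1-en-2-yl)-1,2,4a,5,6,7,8,8a-octahydronaphthalen-1-yl (2E)-2-methylbut-2-enoate
Product: 25 (1S,3S,4aR,5R,6R,8aR)-4a,5-dimethyl-6-[(3-methylbut-2-enoyl)oxy]-2-oxo-3-(prop-1-en-2-yl)decahydronaphthalen-1-yl (2E)-2-methylbut-2-enoate
Conditions: [(Ph3P)CuH]6 (0.3 equiv), degassed C6H6, H2O (3 equiv), rt; aq NH4Cl, 0 °C
Reagents that add atoms: none
Why: Conjugate reduction with Stryker's reagent: hydride goes to C6 of the enone (the ester-conjugated and isolated alkenes react far more slowly), and the copper dienolate is protonated at its α-carbon C7 and not at C12, which gives the β,γ-unsaturated ketone; C7 is the last stereocentre, and the equatorial 7α-isopropenyl (7S) isomer is the thermodynamically preferred one because the axial alternative is 1,3-diaxial to the C5 methyl, so the mildly basic medium and work-up are expected to converge on it.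

Compound list
1 | (3E)-3-methylpent-3-en-2-one | C/C=C(\C)C(C)=O | starting material
2 | triisopropyl{[(3E)-3-methylpenta-1,3-dien-2-yl]oxy}silane | C=C(O[Si](C(C)C)(C(C)C)C(C)C)/C(C)=C/C | intermediate
3 | 2,2,2-trifluoroethyl prop-2-enoate | C=CC(=O)OCC(F)(F)F | starting material
4 | 2,2,2-trifluoroethyl (1R)-2,3-dimethyl-4-[(triisopropylsilyl)oxy]cyclohex-3-ene-1-carboxylate (both C2 epimers) | O=C(OCC(F)(F)F)[C@@H]1CCC(O[Si](C(C)C)(C(C)C)C(C)C)=C(C)C1C | intermediate
5 | {(1R)-2,3-dimethyl-4-[(triisopropylsilyl)oxy]cyclohex-3-en-1-yl}methanol (both C2 epimers) | OC[C@@H]1CCC(O[Si](C(C)C)(C(C)C)C(C)C)=C(C)C1C | intermediate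
6 | ({(4R)-4-[(benzyloxy)methyl]-2,3-dimethylcyclohex-1-en-1-yl}oxy)triisopropylsilane (both C3 epimers) | C(OC[C@@H]1CCC(O[Si](C(C)C)(C(C)C)C(C)C)=C(C)C1C)c1ccccc1 | intermediate
7 | (4R)-4-[(benzyloxy)methyl]-2,3-dimethylcyclohex-2-en-1-one | c1ccccc1COC[C@@H]2CCC(=O)C(C)=C2C | intermediate
8 | vinylmagnesium bromide | C=C[Mg]Br | starting material
9 | {[(3S,4R)-4-[(benzyloxy)methyl]-3-ethenyl-2,3-dimethylcyclohex-1-en-1-yl]oxy}trimethylsilane | c1ccccc1COC[C@@H]2CCC(O[Si](C)(C)C)=C(C)[C@@]2(C)C=C | intermediate (not isolated)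
10 | (2R,3S,4R)-4-[(benzyloxy)methyl]-3-ethenyl-2,3-dimethylcyclohexan-1-one | c1ccccc1COC[C@@H]2CCC(=O)[C@H](C)[C@@]2(C)C=C | intermediate
11 | (1R,2R,3S,4R)-3-ethenyl-4-(hydroxymethyl)-2,3-dimethylcyclohexan-1-ol | OC[C@@H]1CC[C@@H](O)[C@H](C)[C@@]1(C)C=C | intermediate
12 | (1R,2R,3R,4R)-2-ethenyl-4-hydroxy-2,3-dimethylcyclohexane-1-carbaldehyde | O=C[C@@H]1CC[C@@H](O)[C@H](C)[C@@]1(C)C=C | intermediate
13 | 3-methylbut-2-enoyl chloride | CC(C)=CC(=O)Cl | starting material
14 | (1R,2R,3R,4R)-3-ethenyl-4-formyl-2,3-dimethylcyclohexyl 3-methylbut-2-enoate | O=C[C@@H]1CC[C@@H](OC(=O)C=C(C)C)[C@H](C)[C@@]1(C)C=C | intermediate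
15 | but-2-yn-1-ol | CC#CCO | starting material
16 | 2-(but-2-yn-1-yloxy)oxane (racemic) | CC#CCOC1CCCCO1 | intermediate
17 | [1-(oxan-2-yloxy)but-2-yn-1-yl]lithium | CC#CC([Li])OC1CCCCO1 | intermediate (not isolated)
18 | bromo[4-(oxan-2-yloxy)buta-2,3-dien-2-yl]zinc | CC(=C=COC1CCCCO1)[Zn]Br | intermediate (not isolated)
19 | (1R,2R,3R,4R)-3-ethenyl-4-[(1S,2R)-1-hydroxy-2-(oxan-2-yloxy)pent-3-yn-1-yl]-2,3-dimethylcyclohexyl 3-methylbut-2-enoate | CC#C[C@@H](OC1CCCCO1)[C@@H](O)[C@@H]2CC[C@@H](OC(=O)C=C(C)C)[C@H](C)[C@@]2(C)C=C | intermediate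
20 | (2E)-2-methylbut-2-enoyl chloride | C/C=C(\C)C(=O)Cl | starting material
21 | (1S,2R)-1-{(1R,2R,3R,4R)-2-ethenyl-2,3-dimethyl-4-[(3-methylbut-2-enoyl)oxy]cyclohexyl}-2-(oxan-2-yloxy)pent-3-yn-1-yl (2E)-2-methylbut-2-enoate | CC#C[C@@H](OC1CCCCO1)[C@@H](OC(=O)/C(C)=C/C)[C@@H]2CC[C@@H](OC(=O)C=C(C)C)[C@H](C)[C@@]2(C)C=C | intermediate
22 | (1S,2R,4aR,5R,6R,8aR)-4a,5-dimethyl-6-[(3-methylbut-2-enoyl)oxy]-2-(oxan-2-yloxy)-3-(prop-1-en-2-yl)-1,2,4a,5,6,7,8,8a-octahydronaphthalen-1-yl (2E)-2-methylbut-2-enoate | C=C(C)C1=C[C@]2(C)[C@@H](C)[C@H](OC(=O)C=C(C)C)CC[C@H]2[C@H](OC(=O)/C(C)=C/C)[C@@H]1OC3CCCCO3 | intermediate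
23 | (1S,2R,4aR,5R,6R,8aR)-2-hydroxy-4a,5-dimethyl-6-[(3-methylbut-2-enoyl)oxy]-3-(prop-1-en-2-yl)-1,2,4a,5,6,7,8,8a-octahydronaphthalen-1-yl (2E)-2-methylbut-2-enoate | C=C(C)C1=C[C@]2(C)[C@@H](C)[C@H](OC(=O)C=C(C)C)CC[C@H]2[C@H](OC(=O)/C(C)=C/C)[C@@H]1O | intermediate
24 | (1S,4aR,5R,6R,8aR)-4a,5-dimethyl-6-[(3-methylbut-2-enoyl)oxy]-2-oxo-3-(prop-1-en-2-yl)-1,2,4a,5,6,7,8,8a-octahydronaphthalen-1-yl (2E)-2-methylbut-2-enoate | C=C(C)C1=C[C@]2(C)[C@@H](C)[C@H](OC(=O)C=C(C)C)CC[C@H]2[C@H](OC(=O)/C(C)=C/C)C1=O | intermediate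
25 | (1S,3S,4aR,5R,6R,8aR)-4a,5-dimethyl-6-[(3-methylbut-2-enoyl)oxy]-2-oxo-3-(prop-1-en-2-yl)decahydronaphthalen-1-yl (2E)-2-methylbut-2-enoate | C=C(C)[C@@H]1C[C@]2(C)[C@@H](C)[C@H](OC(=O)C=C(C)C)CC[C@H]2[C@H](OC(=O)/C(C)=C/C)C1=O | target

Total step count: 16. Longest linear sequence: 15 (steps 1–9 and 11–16; step 10 prepares the side-chain reagent).

Steps most likely to fail

Step 13 (key step). The vinyl group on the quaternary C5 may be slow to meet the ruthenium vinylcarbene, so that the alkyne is consumed by cross-metathesis with ethene and the material stalls as an acyclic diene or oligomerises. Fallback, from 21 back to 22: the two events are separated. Enyne cross-metathesis of 21 with ethene (3–4 atm, (H2IMes)(PCy3)Cl2Ru=CHPh, CH2Cl2, rt) is driven to the acyclic triene F1, in which C7 and C11 each carry a methylidene. F1 is then closed by diene ring-closing metathesis between the C5 vinyl group and the C7 methylidene with the more reactive Mo(N-2,6-iPr2C6H3)(CHCMe2Ph)[OCMe(CF3)2]2 in toluene with ethene swept out, which forms the same C6=C7 bond and gives 22.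

Step 16. The copper dienolate may be protonated from the face opposite the C5 methyl (axial isopropenyl at C7) or at C12 instead of C7, and the C11=C12 bond may later migrate into conjugation under base or acid. Fallback, from 24 to 25: C7 is treated as a thermodynamic problem in a separate operation instead of relying on the face selectivity of the quench. The reduction is quenched cold into buffer, and the crude product containing the axial 7-epimer of the target F2 is exposed to a catalytic amount of DBU in CH2Cl2 at 0 °C; the reaction is stopped as soon as F2 is consumed. F2 carries its isopropenyl group 1,3-diaxial to the C5 methyl, so epimerisation through the dienolate (fast reprotonation at the α-carbon) should run well ahead of the slower γ-protonation that leads to the conjugated enone, giving 25.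

Step 11. Facial discrimination at the aldehyde may be insufficient (9S/9R mixture), or the organozinc may bond through its methyl-bearing terminus (allenyl carbinol). Fallback, from 14 and back at 24: the adducts are separated, and the 8S,9R diastereomer of 19 F3 is esterified with (2E)-2-methylbut-2-enoic acid under Mitsunobu conditions (PPh3, diisopropyl azodicarboxylate, toluene, 0 °C → rt). This installs the tiglate with inversion at C9 and gives the 8-epimer of 21 F4. F4 is taken through the conditions of steps 13, 14 and 15 via the 8-epimer of 22 F5 and the 8-epimer of 23 F6, and the C8 epimers meet at dienone 24.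

Further compounds
F1 | step 13 | (1S,2R)-1-{(1R,2R,3R,4R)-2-ethenyl-2,3-dimethyl-4-[(3-methylbut-2-enoyl)oxy]cyclohexyl}-4-methyl-3-methylidene-2-(oxan-2-yloxy)pent-4-en-1-yl (2E)-2-methylbut-2-enoate | C=C(C)C(=C)[C@@H](OC1CCCCO1)[C@@H](OC(=O)/C(C)=C/C)[C@@H]2CC[C@@H](OC(=O)C=C(C)C)[C@H](C)[C@@]2(C)C=C
F2 | step 16 | (1S,3R,4aR,5R,6R,8aR)-4a,5-dimethyl-6-[(3-methylbut-2-enoyl)oxy]-2-oxo-3-(prop-1-en-2-yl)decahydronaphthalen-1-yl (2E)-2-methylbut-2-enoate | C=C(C)[C@H]1C[C@]2(C)[C@@H](C)[C@H](OC(=O)C=C(C)C)CC[C@H]2[C@H](OC(=O)/C(C)=C/C)C1=O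
F3 | step 11 | (1R,2R,3R,4R)-3-ethenyl-4-[(1R,2S)-1-hydroxy-2-(oxan-2-yloxy)pent-3-yn-1-yl]-2,3-dimethylcyclohexyl 3-methylbut-2-enoate | CC#C[C@H](OC1CCCCO1)[C@H](O)[C@@H]2CC[C@@H](OC(=O)C=C(C)C)[C@H](C)[C@@]2(C)C=C
F4 | step 11 | (1S,2S)-1-{(1R,2R,3R,4R)-2-ethenyl-2,3-dimethyl-4-[(3-methylbut-2-enoyl)oxy]cyclohexyl}-2-(oxan-2-yloxy)pent-3-yn-1-yl (2E)-2-methylbut-2-enoate | CC#C[C@H](OC1CCCCO1)[C@@H](OC(=O)/C(C)=C/C)[C@@H]2CC[C@@H](OC(=O)C=C(C)C)[C@H](C)[C@@]2(C)C=C
F5 | step 11 | (1S,2S,4aR,5R,6R,8aR)-4a,5-dimethyl-6-[(3-methylbut-2-enoyl)oxy]-2-(oxan-2-yloxy)-3-(prop-1-en-2-yl)-1,2,4a,5,6,7,8,8a-octahydronaphthalen-1-yl (2E)-2-methylbut-2-enoate | C=C(C)C1=C[C@]2(C)[C@@H](C)[C@H](OC(=O)C=C(C)C)CC[C@H]2[C@H](OC(=O)/C(C)=C/C)[C@H]1OC3CCCCO3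
F6 | step 11 | (1S,2S,4aR,5R,6R,8aR)-2-hydroxy-4a,5-dimethyl-6-[(3-methylbut-2-enoyl)oxy]-3-(prop-1-en-2-yl)-1,2,4a,5,6,7,8,8a-octahydronaphthalen-1-yl (2E)-2-methylbut-2-enoate | C=C(C)C1=C[C@]2(C)[C@@H](C)[C@H](OC(=O)C=C(C)C)CC[C@H]2[C@H](OC(=O)/C(C)=C/C)[C@H]1O
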